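**Retrosynthetic overview**
- C10–C11 is cut last. The target comes from a lactone-bearing trans-cyclopropyl pinacol boronate (C1–C10) and an (E)-iodovinyl trans-oxirane (C11–C22). In the forward sense the cyclopropyl carbon shifts 1,2 from boron to C11 while the oxirane opens, which gives the 12E alkene and the C14 oxygen; C–B is then oxidised to C–OH at C11.
- Fragment 1 (boronate): the eight-membered lactone is closed by ring-closing metathesis of a pent-4-enoate. The C7 carbinol comes from iridium-catalysed allylation of a cyclopropylmethanol. The cyclopropane comes from Charette cyclopropanation of (E)-3-borylallyl alcohol, made from propargyl alcohol.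
- Fragment 2 (oxirane): Takai iodo-olefination of an epoxy aldehyde, which comes from Sharpless epoxidation of (2E,5Z)-undecadienol. The dienol is made from a pentyl cuprate, acetylene and vinyloxirane in one flask.
- Ring order: cyclopropane first, then the eight-membered lactone. The oxirane is built in parallel and consumed in the last step.

Assumption: the given SMILES reads (4Z,7R,8R,10R,11R,12E,14S,16Z) in solandelactone numbering (C1 = lactone carbonyl), which is used throughout; Bpin = 4,4,5,5-tetramethyl-1,3,2-dioxaborolan-2-yl.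

**Step 1**
Reactants: 1 prop-2-yn-1-ol
Product: 2 (E)-3-(Bpin)prop-2-en-1-ol
Conditions: B2pin2 (1.1 equiv), CuCl (5 mol%), Xantphos (5 mol%), NaOtBu (10 mol%), MeOH (2 equiv), THF, rt
Reagents that add atoms: bis(pinacolato)diboron, CC1(C)OB(OC1(C)C)B1OC(C)(C)C(C)(C)O1
Why: Copper-catalysed formal hydroboration, in which syn borylcupration puts boron on the terminal carbon and methanol protonates the C–Cu bond with retention, gives the E alkenylboronate and tolerates the free alcohol.

**Step 2**
Reactants: 2 (E)-3-(Bpin)prop-2-en-1-ol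
Product: 3 [(1R,2R)-2-(Bpin)cyclopropyl]methanol (trans)
Conditions: Et2Zn (2.2 equiv), CH2I2 (4.4 equiv), (4S,5S)-2-butyl-N,N,N',N'-tetramethyl-1,3,2-dioxaborolane-4,5-dicarboxamide (1.2 equiv), CH2Cl2, −10 °C → rt; aq NH4Cl work-up (no peroxide)
Reagents that add atoms: diiodomethane, ICI
Why: In this Charette asymmetric Simmons–Smith cyclopropanation the zinc alkoxide binds the chiral dioxaborolane and methylene is delivered stereospecifically to one face, so the E alkene gives the trans ring and the (S,S) ligand (antipode of the one that gives the (1S,2S) product from cinnamyl alcohol) sets C8 and C10.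

**Step 3**
Reactants: 3 [(1R,2R)-2-(Bpin)cyclopropyl]methanol; 4 allyl acetate
Product: 6 (1R)-1-[(1R,2R)-2-(Bpin)cyclopropyl]but-3-en-1-ol, via aldehyde 5 (not isolated)
Conditions: [Ir(cod)Cl]2 (2.5 mol%), (R)-BINAP (5 mol%), 4-chloro-3-nitrobenzoic acid (10 mol%), Cs2CO3 (20 mol%), 4 (5 equiv), THF, 100 °C, sealed tube
Reagents that add atoms: none
Why: In this Krische transfer-hydrogenative allylation from the alcohol oxidation level the cyclometalated π-allyliridium benzoate dehydrogenates 3 to 5 and adds allyl through a closed chair to the Re face under catalyst control, which sets C7 as R (to be checked by Mosher analysis) without a separate oxidation and without touching the C–B bond.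

**Step 4**
Reactants: 6 (1R)-1-[(1R,2R)-2-(Bpin)cyclopropyl]but-3-en-1-ol; 7 pent-4-enoyl chloride
Product: 8 (1R)-1-[(1R,2R)-2-(Bpin)cyclopropyl]but-3-enyl pent-4-enoate
Conditions: 7 (1.2 equiv), Et3N (1.5 equiv), DMAP (10 mol%), CH2Cl2, 0 °C → rt
Reagents that add atoms: none
Why: DMAP-catalysed acylation of a secondary alcohol breaks no bond at a stereocentre and leaves the boronate inert.

**Step 5**
Reactants: 8 (1R)-1-[(1R,2R)-2-(Bpin)cyclopropyl]but-3-enyl pent-4-enoate
Product: 9 (5Z,8R)-8-[(1R,2R)-2-(Bpin)cyclopropyl]-3,4,7,8-tetrahydro-2H-oxocin-2-one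
Conditions: second-generation Grubbs catalyst RuCl2(=CHPh)(PCy3)(H2IMes) (2 × 5 mol%), CH2Cl2 (1 mM), reflux
Reagents that add atoms: none
Why: Ring-closing metathesis of two terminal alkenes is driven by loss of ethene, the eight-membered ring can hold only the Z alkene (C4=C5), and high dilution suppresses dimers.

**Step 6**
Reactants: 10 pentylmagnesium bromide; 11 acetylene; 12 2-vinyloxirane (racemic)
Product: 15 (2E,5Z)-undeca-2,5-dien-1-ol, via dipentylcuprate 13 (not isolated), via bis[(Z)-hept-1-enyl]cuprate 14 (not isolated)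
Conditions: 10 (2.0 equiv), CuBr·SMe2 (1.0 equiv), Et2O/Me2S, −40 °C; 11 (2.0 equiv), −50 → −25 °C; 12 (0.9 equiv), −40 → 0 °C; aq NH4Cl/NH3
Reagents that add atoms: none
Why: Normant carbocupration of acetylene is a syn addition and fixes the 16Z alkene, and the SN2' opening of vinyloxirane through its s-trans conformer gives mainly the E allylic alcohol, the minor 2Z isomer being removed by chromatography.

**Step 7**
Reactants: 15 (2E,5Z)-undeca-2,5-dien-1-ol
Product: 16 {(2S,3S)-3-[(Z)-oct-2-enyl]oxiran-2-yl}methanol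
Conditions: Ti(OiPr)4 (10 mol%), L-(+)-diisopropyl tartrate (12 mol%), t-BuOOH (2 equiv, decane), 4 Å MS, CH2Cl2, −20 °C
Reagents that add atoms: tert-butyl hydroperoxide, CC(C)(C)OO
Why: Sharpless asymmetric epoxidation touches only the allylic alkene, and L-(+)-tartrate gives the (2S,3S) trans-epoxy alcohol (as with (E)-hex-2-en-1-ol), which sets C13 and the final C14 oxygen stereocentre.

**Step 8**
Reactants: 16 {(2S,3S)-3-[(Z)-oct-2-enyl]oxiran-2-yl}methanol
Product: 17 (2R,3S)-3-[(Z)-oct-2-enyl]oxirane-2-carbaldehyde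
Conditions: TEMPO (10 mol%), PhI(OAc)2 (1.1 equiv), CH2Cl2, rt
Reagents that add atoms: none
Why: Oxoammonium oxidation of the primary alcohol stops at the aldehyde under nearly neutral conditions, so the oxirane and the Z alkene survive; the descriptor at C13 changes only through CIP priorities.

**Step 9**
Reactants: 17 (2R,3S)-3-[(Z)-oct-2-enyl]oxirane-2-carbaldehyde
Product: 18 (2S,3S)-2-[(E)-2-iodoethenyl]-3-[(Z)-oct-2-enyl]oxirane
Conditions: CrCl2 (6 equiv), CHI3 (2 equiv), THF/1,4-dioxane, 0 °C
Reagents that add atoms: iodoform, IC(I)I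
Why: In the Takai olefination the gem-dichromium reagent adds to the aldehyde and eliminates to the E alkenyl iodide (C11=C12) under non-basic conditions at 0 °C that spare the oxirane.

**Step 10**
Reactants: 9 (5Z,8R)-8-[(1R,2R)-2-(Bpin)cyclopropyl]-3,4,7,8-tetrahydro-2H-oxocin-2-one; 18 (2S,3S)-2-[(E)-2-iodoethenyl]-3-[(Z)-oct-2-enyl]oxirane
Product: 23 target, via alkenyllithium 19 (not isolated), via lithium boronate complex 20 (not isolated), via allylic boronate silyl ether 21 (not isolated), via 14-O-trimethylsilyl ether 22 (not isolated)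
Conditions: 18, t-BuLi (2.0 equiv), Et2O, −78 °C; cannula into 9 (1.05 equiv), THF/Et2O, −100 °C; TMSOTf (1.2 equiv), −100 → −20 °C; pH 7 buffer wash; NaBO3·4H2O (5 equiv), THF/H2O, rt; 0.5 M aq citric acid, rt
Reagents that add atoms: sodium perborate, [Na+].[Na+].O[B-]1(O)OO[B-](O)(O)OO1 (oxygen on C11); trimethylsilyl triflate, C[Si](C)(C)OS(=O)(=O)C(F)(F)F (silyl group of 21 and 22 only)
Why: Proposed new method: a vinylogous (SN2'-type) 1,2-metalate shift with 1,4-chirality transfer, in which 19 adds to the boron of 9 to give tetracoordinate 20 and silylation of the oxirane oxygen makes C13–O a leaving group conjugated through C11=C12 with the electron-rich B–C10 bond, so C10 migrates from boron to C11 with retention at C10 while the π bond moves to C12=C13 and the oxirane opens; reaction through the s-trans conformer with the migrating group anti to the departing C13–O bond converts the E-alkenyl (13S,14S)-oxirane into the 12E alkene with 11R boron (C14–O is never broken), stereoretentive C–B oxidation gives the 11R alcohol, and inverse addition at −100 °C is expected to let boron outrun the lactone carbonyl for 19; the closest known reaction types are the silyl-triflate-promoted 1,2-metalate rearrangement of boronates from lithiated epoxides, the SN2'-type rearrangement of boronates from 3-chloro-1-lithiopropene, the 1,2-metalate rearrangement/anti-SN2' elimination of ortho-lithiated benzylamine boronates and the anti-SN2' opening of vinyloxiranes by cuprates, none of which joins an acyclic epoxy-alkenyl unit to a boronic ester with transfer of chirality.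

**Compound list**
1 | prop-2-yn-1-ol | C#CCO | starting material
2 | (E)-3-(Bpin)prop-2-en-1-ol | OC/C=C/B1OC(C)(C)C(C)(C)O1 | intermediate
3 | [(1R,2R)-2-(Bpin)cyclopropyl]methanol | CC1(C)OB(OC1(C)C)[C@@H]2C[C@H]2CO | intermediate
4 | allyl acetate | C=CCOC(C)=O | starting material
5 | (1R,2R)-2-(Bpin)cyclopropanecarbaldehyde | CC1(C)OB(OC1(C)C)[C@@H]2C[C@H]2C=O | intermediate
6 | (1R)-1-[(1R,2R)-2-(Bpin)cyclopropyl]but-3-en-1-ol | CC1(C)OB(OC1(C)C)[C@@H]2C[C@H]2[C@H](O)CC=C | intermediate
7 | pent-4-enoyl chloride | C=CCCC(=O)Cl | starting material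
8 | (1R)-1-[(1R,2R)-2-(Bpin)cyclopropyl]but-3-enyl pent-4-enoate | CC1(C)OB(OC1(C)C)[C@@H]2C[C@H]2[C@H](OC(=O)CCC=C)CC=C | intermediate
9 | (5Z,8R)-8-[(1R,2R)-2-(Bpin)cyclopropyl]-3,4,7,8-tetrahydro-2H-oxocin-2-one | CC1(C)OB(OC1(C)C)[C@@H]2C[C@H]2[C@H]3C/C=C\CCC(=O)O3 | intermediate
10 | pentylmagnesium bromide | CCCCC[Mg]Br | starting material
11 | acetylene | C#C | starting material
12 | 2-vinyloxirane (racemic) | C=CC1CO1 | starting material
13 | bromomagnesium dipentylcuprate | CCCCC[Cu-]CCCCC.[Mg+]Br | intermediate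
14 | bromomagnesium bis[(Z)-hept-1-enyl]cuprate | CCCCC/C=C\[Cu-]/C=C\CCCCC.[Mg+]Br | intermediate
15 | (2E,5Z)-undeca-2,5-dien-1-ol | CCCCC/C=C\C/C=C/CO | intermediate
16 | {(2S,3S)-3-[(Z)-oct-2-enyl]oxiran-2-yl}methanol | CCCCC/C=C\C[C@@H]1O[C@H]1CO | intermediate
17 | (2R,3S)-3-[(Z)-oct-2-enyl]oxirane-2-carbaldehyde | CCCCC/C=C\C[C@@H]1O[C@H]1C=O | intermediate
18 | (2S,3S)-2-[(E)-2-iodoethenyl]-3-[(Z)-oct-2-enyl]oxirane | CCCCC/C=C\C[C@@H]1O[C@H]1/C=C/I | intermediate
19 | (E)-2-{(2S,3S)-3-[(Z)-oct-2-enyl]oxiran-2-yl}ethenyllithium | CCCCC/C=C\C[C@@H]1O[C@H]1/C=C/[Li] | intermediate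
20 | lithium (pinacolato)borate carrying the cyclopropyl group of 9 and the epoxy-alkenyl group of 19 on boron | [Li+].CCCCC/C=C\C[C@@H]1O[C@H]1/C=C/[B-]2(OC(C)(C)C(C)(C)O2)[C@@H]3C[C@H]3[C@H]4C/C=C\CCC(=O)O4 | intermediate
21 | (11R,12E,14S)-11-deoxy-11-(Bpin)-14-O-trimethylsilyl derivative of the target | CCCCC/C=C\C[C@H](O[Si](C)(C)C)/C=C/[C@@H](B1OC(C)(C)C(C)(C)O1)[C@@H]2C[C@H]2[C@H]3C/C=C\CCC(=O)O3 | intermediate
22 | 14-O-trimethylsilyl derivative of the target | CCCCC/C=C\C[C@H](O[Si](C)(C)C)/C=C/[C@@H](O)[C@@H]1C[C@H]1[C@H]2C/C=C\CCC(=O)O2 | intermediate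
23 | target | CCCCC/C=C\C[C@H](O)/C=C/[C@@H](O)[C@@H]1C[C@H]1[C@H]1C/C=C\CCC(=O)O1 | target

**Totals**
- Total step count: 10.
- Longest linear sequence: 6 (steps 1–5, then step 10). The other arm is 5 (steps 6–9, then step 10).

**Three steps most likely to fail**

**Step 10 (new reaction).**
- Risks:
  - Alkenyllithium 19 may attack the lactone instead of boron.
  - TMSOTf may ionise the vinyloxirane, or oxygen may migrate instead of carbon, which would erode the chirality transfer.
  - A syn instead of an anti course would give the C11 epimer.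
- Fallback: known chemistry that sets out from 9 and 16 and comes back at 23.
  - Left half: Matteson homologation of 9 with LiCH2Cl made in situ (ICH2Cl, n-BuLi, THF, −78 °C → rt) gives the cyclopropylmethyl boronate F1. NaBO3·4H2O gives the primary alcohol F2, and Dess–Martin periodinane gives the lactone aldehyde F3.
  - Right half: 16 is converted with PPh3/CCl4 into the epoxy chloride F4. Double elimination with n-BuLi (3 equiv, THF, −78 °C) gives the propargylic alcohol F5 with C14 untouched. Hydrostannation (Bu3SnH, PdCl2(PPh3)2) gives the E vinylstannane F6, and iodine gives the vinyl iodide F7.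
  - Union: Nozaki–Hiyama–Kishi coupling of F3 with F7 (CrCl2, 1% NiCl2, DMSO) forms C11–C12. It gives 23 together with its C11 epimer solandelactone E F8, which is removed by chromatography.

**Step 5 (eight-membered ring-closing metathesis).**
- Risk: the ester prefers a conformer that keeps the two alkenes apart, so dimers and oligomers can dominate.
- Fallback: lactonisation of a Z hydroxy acid, which sets out from 6 and comes back at 9.
  - TESCl/imidazole gives the silyl ether F9.
  - Ozonolysis (O3, then PPh3) gives the β-silyloxy aldehyde F10.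
  - Z-selective Wittig reaction with the ylide from (3-carboxypropyl)triphenylphosphonium bromide (NaHMDS, THF, −78 °C) gives the Z acid F11.
  - AcOH/THF/H2O gives the hydroxy acid F12.
  - Yamaguchi conditions (2,4,6-trichlorobenzoyl chloride, Et3N; then DMAP, toluene, high dilution) pass through the mixed anhydride F13 and close the ring to 9.

**Step 3 (allylation at the alcohol oxidation level).**
- Risks: slow dehydrogenation of the boryl-substituted cyclopropylmethanol at 100 °C, modest diastereocontrol, or a facial sense opposite to the one assumed.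
- Fallback: a stoichiometric chiral allylborane on the isolated aldehyde, which sets out from 3 and comes back at 6.
  - TEMPO/PhI(OAc)2 gives 5 as an isolated compound.
  - Brown allylboration follows, with B-allyldiisopinocampheylborane of the (−)-α-pinene series (Et2O, −78 °C). This series attacks the Re face, the antipode of the series that gives (S)-1-phenylbut-3-en-1-ol from benzaldehyde.
  - Ethanolamine work-up in place of peroxide spares the cyclopropyl C–B bond and gives 6.

**Further compounds**
F1 | step 10 | (5Z,8R)-8-{(1R,2R)-2-[(Bpin)methyl]cyclopropyl}-3,4,7,8-tetrahydro-2H-oxocin-2-one | CC1(C)OB(OC1(C)C)C[C@@H]2C[C@H]2[C@H]3C/C=C\CCC(=O)O3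
F2 | step 10 | (5Z,8R)-8-[(1R,2R)-2-(hydroxymethyl)cyclopropyl]-3,4,7,8-tetrahydro-2H-oxocin-2-one | OC[C@@H]1C[C@H]1[C@H]2C/C=C\CCC(=O)O2
F3 | step 10 | (1R,2R)-2-[(5Z,8R)-2-oxo-3,4,7,8-tetrahydro-2H-oxocin-8-yl]cyclopropanecarbaldehyde | O=C[C@@H]1C[C@H]1[C@H]2C/C=C\CCC(=O)O2
F4 | step 10 | (2R,3S)-2-(chloromethyl)-3-[(Z)-oct-2-enyl]oxirane | CCCCC/C=C\C[C@@H]1O[C@H]1CCl
F5 | step 10 | (3S,5Z)-undec-5-en-1-yn-3-ol | CCCCC/C=C\C[C@H](O)C#C
F6 | step 10 | (1E,3S,5Z)-1-(tributylstannyl)undeca-1,5-dien-3-ol | CCCCC/C=C\C[C@H](O)/C=C/[Sn](CCCC)(CCCC)CCCC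
F7 | step 10 | (1E,3S,5Z)-1-iodoundeca-1,5-dien-3-ol | CCCCC/C=C\C[C@H](O)/C=C/I
F8 | step 10 | solandelactone E (11S epimer of 23) | CCCCC/C=C\C[C@H](O)/C=C/[C@H](O)[C@@H]1C[C@H]1[C@H]1C/C=C\CCC(=O)O1
F9 | step 5 | triethylsilyl ether of 6 | CC1(C)OB(OC1(C)C)[C@@H]2C[C@H]2[C@H](O[Si](CC)(CC)CC)CC=C
F10 | step 5 | (3R)-3-[(1R,2R)-2-(Bpin)cyclopropyl]-3-(triethylsilyloxy)propanal | CC1(C)OB(OC1(C)C)[C@@H]2C[C@H]2[C@H](O[Si](CC)(CC)CC)CC=O
F11 | step 5 | (4Z,7R)-7-[(1R,2R)-2-(Bpin)cyclopropyl]-7-(triethylsilyloxy)hept-4-enoic acid | CC1(C)OB(OC1(C)C)[C@@H]2C[C@H]2[C@H](O[Si](CC)(CC)CC)C/C=C\CCC(=O)O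
F12 | step 5 | (4Z,7R)-7-[(1R,2R)-2-(Bpin)cyclopropyl]-7-hydroxyhept-4-enoic acid | CC1(C)OB(OC1(C)C)[C@@H]2C[C@H]2[C@H](O)C/C=C\CCC(=O)O
F13 | step 5 | mixed anhydride of F12 with 2,4,6-trichlorobenzoic acid | CC1(C)OB(OC1(C)C)[C@@H]2C[C@H]2[C@H](O)C/C=C\CCC(=O)OC(=O)c3c(Cl)cc(Cl)cc3Cl
F0 | step 3 | none | none
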